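Time eats target here, and autumn, spring and summer carry the same charge but differ in how they spend it.

| flask | substrate | partner | remark | time |
|---|---|---|---|---|
| Thursday's | 0.050 M | 0.10 M | run made earlier |  |
| Sunday's | 0.050 M | 0.14 M | run made earlier |  |
| Tuesday's | 0.050 M | 0.22 M | run made earlier |  |
| autumn | 0.050 M | 0.100 M | everything together at the start | 25 min |
| spring | 0.050 M (fed, over 15 min) | 0.100 M | all else is in the flask from the start; the feed brings no volume worth counting | 25 min |
| summer | 0.050 M | 0.100 M (fed, over 15 min) | all else is in the flask from the start; the feed brings no volume worth counting | 25 min |

| run | time / min | target / % |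
|---|---|---|
| Thursday's | 4.00 | 61.5 |
| Thursday's | 8.00 | 69.3 |
| Thursday's | 12.0 | 65.2 |
| Thursday's | 15.0 | 57.1 |
| Thursday's | 20.0 | 48.0 |
| Thursday's | 25.0 | 41.6 |
| Sunday's | 2.50 | 51.9 |
| Sunday's | 4.00 | 63.0 |
| Sunday's | 6.00 | 61.3 |
| Sunday's | 10.0 | 47.6 |
| Sunday's | 20.0 | 20.9 |
| Sunday's | 30.0 | 11.8 |
| Tuesday's | 5.00 | 48.6 |
| Tuesday's | 10.0 | 19.0 |
| Tuesday's | 15.0 | 8.4 |
| Tuesday's | 20.0 | 1.8 |
| Tuesday's | 25.0 | 1.2 |
| Tuesday's | 30.0 | 1.0 |

(readings scatter by 1 percentage point)

- a reading or a percentage of target counts all its forms, free or not

- the flask with the highest amount of target, in percent of the substrate charged ("all alike" if they lie within 1.5 percentage points) (autumn / spring / summer / all alike)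
- final target, as a percentage of the substrate charged, in autumn
- final target, as a percentage of the substrate charged, in spring
- final target, as a percentage of the substrate charged, in summer

Thursday's run held 69.3% of target at 8.00 min but 41.6% at 25.0 min. Partner stood at twice the substrate, so if making target takes one partner and over-reaction one more, the partner left once the substrate has reacted matches the target. The loss is then second order with equal amounts, the straight line of step growth, and the inverse of the fraction left climbs steadily. From the readings at 15.0 min and 25.0 min I read an over-reaction clock, the second-order half-life of a full charge of target, as 15.3 min. With equal amounts the fraction left is one over one plus exposure divided by clock, so two times count: that clock and the exposure, the time target spends beside partner.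

Autumn repeats Thursday's charges, so I took its 41.6%. For summer I counted the full charge as target at the end of the feed and started the exposure there, which leaves 10.0 min, shorter than the clock, and gives 60.5%. For spring I let target appear on average midway through the feed, so the exposure is 17.5 min, which gives 46.7%.

The forecast named summer, with 41.5% for autumn, 46.5% for spring and 49.5% for summer, reasoning that in summer “partner is starved while substrate is present”. My summer figure stands 11 percentage points above its number.

The flasks gave 41.9% in autumn, 44.9% in spring and 57.1% in summer, the highest. Summer already held 19.2% of over-reaction product at 15.0 min, so its loss had begun before my exposure started. Read through the clock, summer's figure is an exposure of 11.5 min, and autumn's is 21.2 min.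

    substrate → intermediate (k = 0.0121 /s)
    partner + intermediate → target (k = 0.152 /M/s)
    partner + target → over-reaction product (k = 0.0243 /M/s)
    crystals ⇌ target, rate k4*(cs4 - [target]) while solid is left; crystals form when [target] > cs4 (solubility = 23.0 mM, k = 1.12 /s)

Summer's recipe with 0.085 M of substrate charges 0.0150 M of partner beyond one per substrate. The clock scaled to that charge is 9.01 min, and I let this extra partner fade pseudo-first-order on that clock, so over 10.0 min I get 11.8% of over-reaction product and 88.2% of target. That flask gave 12.5% of over-reaction product and 82.6% of target, with 4.95% still intermediate.

All runs come from a simulation with constants of no real substance.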